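## Structural features

The target is an eleven-membered carbocycle of the humulane type. Going round the ring: a quaternary gem-dimethyl carbon (C1), three methylenes (C2–C4), a trisubstituted oxirane on C5 (methyl-bearing) and C6, two methylenes (C7, C8), a trisubstituted enoic acid C9(CO2H)=C10, and a benzoyloxy methine C11 that closes back to C1. There are three stereocentres. C5 and C6 are adjacent and form a trans epoxide (C4 and C7 on opposite sides, 5R,6R). C11 (R) stands alone between the quaternary carbon and the enoate, at least four ring atoms from the epoxide, so it cannot relay its configuration by a simple 1,2- or 1,3-effect. In C9=C10 the ring carbons C8 and C11 are cis (E by the CIP rules, carboxyl trans to C11). The fragile groups are the acid-labile trisubstituted epoxide beside a free carboxylic acid, the allylic benzoate (hydrolysis, migration, ionisation), and, in precursors, an aldehyde whose only α-hydrogen sits on C11. The real difficulty is to close a strained medium ring with the E geometry of C5=C6 already secured, and then to set the epoxide in the correct absolute sense relative to the remote C11. The key step exploits the segment C4–C5(CH3)=C6–C7–C8: a methyl-branched E alkene flanked by methylenes is what syn methylmetalation of a terminal alkyne C5≡C6 gives when the metal at C6 is then replaced by a two-carbon electrophile.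

## Logic of the disconnections

28 ⇒ 27. The O–allyl bond of an ester is cut. The acid and the epoxide should coexist only in the last flask, so every earlier step runs on a neutral ester. The forward step must cleave this ester under neutral conditions that spare the oxirane and the allylic benzoate.

27 ⇒ 26. The C5–O and C6–O bonds are cut. A concerted oxygen transfer to an E alkene gives the trans epoxide stereospecifically, so two stereocentres are traded for one alkene geometry. The forward step must choose C5=C6 over two other alkenes and choose the face that gives 5R,6R on a macrocycle.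

26 ⇒ 25 ⇒ 24. The benzoate O–acyl bond and then an O–Si bond are cut. A benzoate at C11 would migrate to a free C10 hydroxyl and would acidify the C11 hydrogen of the aldehyde, so C11 stays silylated until the ring is closed. The forward steps must free a hindered secondary ether without harming the enoate.

24 ⇒ 23. The C9=C10 double bond is cut. This ring bond can be made from a stabilised carbanion and an aldehyde, and the inherent geometry of that olefination (ester trans to C11) is also the ring-cis geometry required. The ring becomes a chain with one stereocentre. The forward step needs high dilution and a base mild enough not to epimerise C11.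

23 ⇒ 22 ⇒ 21. The oxidation level at C10 is adjusted and the primary silyl ether is restored. The forward steps need a selective cleavage of the primary over the hindered secondary silyl ether and a non-epimerising oxidation.

21 ⇒ 18 + 19, and 18 ⇒ 17. The C8–C9 bond is cut. C9 is a doubly stabilised carbanion in 19 and C8 a primary electrophile in 18, so C9 and the carboxyl carbon come from a commercial two-carbon reagent. The forward step needs SN2 substitution without elimination of the homoallylic iodide and without dialkylation.

17 ⇒ 12 + 13 + 14. The C5–CH3 and C6–C7 bonds are cut. Both can be formed across one alkyne in one flask, with the alkene geometry following from a syn addition. The chain is reduced to a terminal alkyne that carries the single stereocentre. The forward step needs methyl delivery to the internal carbon and protecting groups inert to 13.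

12 ⇒ 11 ⇒ 10. The protecting groups are exchanged. The cyclic ketal that best differentiates the three hydroxyls of 2 would not tolerate 13, so it is replaced by two silyl ethers once the alkyne is in place.

10 ⇒ 9. The triple bond is cut back to an aldehyde, removing C6. The forward step is a one-carbon homologation under mild base.

9 ⇒ 8 ⇒ 7 ⇒ 4 + 5. The C2–C3 bond is cut (as C2=C3). The neopentyl position C2 is a poor SN2 site but a good aldehyde for olefination, and 5 brings C3–C5 with a masked oxygen at C5. The alkene geometry is irrelevant because it is hydrogenated.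

4 ⇒ 3 ⇒ 2 ⇒ 1. The four carbons C10, C11, C1 and C2, the gem-dimethyl group and the C11 oxygen with its configuration come from the chiral pool. The forward steps only need to tell the neopentyl hydroxyl from the vicinal diol.

## Other disconnections considered

Alternative 1: The cut removes C5–C6 and the C6–O bond of the oxirane together, which opens the ring and leaves the seco keto sulfonium salt A1 (C5 methyl ketone, diphenylsulfonium on C6, enoate and benzoate already present).
- Forward step: LiN(SiMe3)2 would deprotonate C6, the ylide would add to the C5 carbonyl to close the ring, and the alkoxide would displace the sulfide to give the epoxy allyl ester A2, which is the same compound as 27.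
- In its favour: ring and epoxide arise in one operation, the enoate can be made earlier by an intermolecular olefination, and no oxidant has to choose among three alkenes. In end-game step count it is the better plan.
- Against it: C5 and C6 are both created during an eleven-membered ring closure with only the remote C11 to bias them. Neither the trans relationship, which depends on the geometry of betaine formation and not on a stereospecific event, nor the absolute sense is under defined control. The methyl ketone can be enolised, the salt has β-hydrogens at C7 that allow elimination, and the ylide can react intermolecularly.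
- Comparison: the chosen plan fixes the geometry by a stereospecific syn addition before any ring exists and sets the epoxide with a chiral reagent. In the use of the chiral pool for C11 the two plans are equal.

Alternative 2: The C5=C6 π bond is traced back to a σ bond C5–C11, giving the trans-fused six–seven hydroxy mesylate A3.
- Forward step: KOtBu would form the C11 alkoxide, which would push out the C6 mesylate through the antiperiplanar C5–C11 bond (Grob fragmentation) and release the keto diene ester A4.
- In its favour: the medium ring appears by fragmentation of a bicycle and not by an entropically costly cyclisation, which is better than the ring closure of the chosen plan. The E geometry follows from a stereospecific antiperiplanar arrangement, which is equal to the reliability of syn carbometalation. The ring-cis C9=C10 is inherited from the seven-membered ring.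
- Against it: every stereocentre of A3 is destroyed, so C11 must afterwards be set by reagent-controlled reduction of the C11 carbonyl of A4, where the chosen plan takes it from the chiral pool. A3 itself needs three contiguous stereocentres, two of them fully substituted, in a defined relative arrangement (angular methyl and mesylate cis, hydroxyl trans), which will cost more steps than an acyclic chain. The enoate must also survive KOtBu.
- Comparison: the late epoxidation would face the same macrocyclic face-selection problem as in the chosen plan (equal). Overall step economy is expected to be worse.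

Alternative 3: The cut is made at C4–C5 and at the C6–O bond, dividing the molecule into the (S)-α-chloro ketone A5 (C5–C8) and the Grignard reagent A6 (C4–C1, C11, C10).
- Forward step: addition of A6 to the carbonyl of A5 anti to chlorine (Cornforth or polar Felkin–Anh control) and displacement of chloride by the alkoxide with inversion would give the acyclic trans epoxide A7 with all three stereocentres.
- In its favour: the epoxide configuration is set in an open chain by 1,2-induction and a stereospecific SN2 closure, independent of any macrocyclic conformation. On this point, and in convergence, it is better than the chosen plan. The pantolactone-derived half is used in the same way (equal).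
- Against it: A5 is an enolisable, configurationally labile α-chloro ketone that must face a basic Grignard reagent, and methyl ketones usually give weaker facial control than aldehydes. The trisubstituted epoxide of A7 must then survive about ten further operations, including iodination at C8, two deprotections, two oxidations and the ring closure. The C8 alcohol stage is a 3,4-epoxy alcohol prone to cyclisation.
- Comparison: the chosen plan carries a robust alkene through these steps and introduces the epoxide one step before the end. The step count is comparable, with one more class of protecting group in this alternative.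

Key step: step 10

Remarks and assumptions:
- Compounds 1, 5, 13, 14 and 19 and all reagents are taken as commercially available.
- TBS = tert-butyldimethylsilyl.
- Cyclic compounds are named with the ring numbering C1–C11 used above.
- The C11 centre is labelled S in 1–23 and R in 24–28 only because the CIP rank of C10 changes when it becomes an alkene carbon; no inversion occurs.
- Compounds 21–23 are mixtures of epimers at C9, so this centre is left undefined.
- The bis-silyl form of the alkyne is retained for the key step, reached by protecting-group exchange at the alkyne stage.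

## Route

Step 1
Reactants: 1 (S)-pantolactone [(3S)-3-hydroxy-4,4-dimethyloxolan-2-one]
Product: 2 (2S)-3,3-dimethylbutane-1,2,4-triol
Conditions: LiAlH4, THF, 0 °C → reflux; Na2SO4·10H2O quench
Reagents that add atoms: none
Why: Hydride reduction of the lactone to the diol, giving the triol; the carbinol centre is present as an alkoxide during the reduction and has no pathway for epimerisation, so the S configuration is kept.

Step 2
Reactants: 2 (2S)-3,3-dimethylbutane-1,2,4-triol
Product: 3 2-[(4S)-2,2-dimethyl-1,3-dioxolan-4-yl]-2-methylpropan-1-ol
Conditions: 2,2-dimethoxypropane, p-TsOH·H2O (cat.), acetone, rt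
Reagents that add atoms: 2,2-dimethoxypropane, COC(C)(C)OC
Why: Acid-catalysed transketalisation under thermodynamic control; the five-membered dioxolane across the vicinal diol (C10, C11) is favoured over the six-membered dioxane, which would hold an axial ketal methyl, so the neopentyl C2 hydroxyl should remain free.

Step 3
Reactants: 3 2-[(4S)-2,2-dimethyl-1,3-dioxolan-4-yl]-2-methylpropan-1-ol
Product: 4 2-[(4S)-2,2-dimethyl-1,3-dioxolan-4-yl]-2-methylpropanal
Conditions: Dess–Martin periodinane, pyridine, CH2Cl2, 0 °C → rt
Reagents that add atoms: none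
Why: Dess–Martin oxidation of a primary alcohol; the aldehyde has a quaternary α-carbon and cannot enolise, and pyridine buffers the acetic acid so the ketal is kept.

Step 4
Reactants: 4 2-[(4S)-2,2-dimethyl-1,3-dioxolan-4-yl]-2-methylpropanal; 5 (3-benzyloxypropyl)triphenylphosphonium bromide
Product: 7 (4S)-4-[(3Z)-6-(benzyloxy)-2-methylhex-3-en-2-yl]-2,2-dimethyl-1,3-dioxolane, via phosphonium ylide 6 (not isolated)
Conditions: 5, KN(SiMe3)2, THF, 0 °C; then 4, −78 °C → rt
Reagents that add atoms: none
Why: Wittig olefination forming C2=C3; a non-stabilised ylide is reactive enough for the hindered neopentyl aldehyde and should give mainly the Z alkene, whose geometry is of no consequence because it is hydrogenated next.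

Step 5
Reactants: 7 (4S)-4-[(3Z)-6-(benzyloxy)-2-methylhex-3-en-2-yl]-2,2-dimethyl-1,3-dioxolane
Product: 8 5-[(4S)-2,2-dimethyl-1,3-dioxolan-4-yl]-5-methylhexan-1-ol
Conditions: H2 (1 atm), Pd/C (10 wt %), EtOAc–EtOH, rt
Reagents that add atoms: none
Why: Heterogeneous catalytic hydrogenation saturates C2=C3 and hydrogenolyses the benzyl ether in the same operation; the ketal is stable in neutral medium.

Step 6
Reactants: 8 5-[(4S)-2,2-dimethyl-1,3-dioxolan-4-yl]-5-methylhexan-1-ol
Product: 9 5-[(4S)-2,2-dimethyl-1,3-dioxolan-4-yl]-5-methylhexanal
Conditions: Dess–Martin periodinane, pyridine, CH2Cl2, 0 °C → rt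
Reagents that add atoms: none
Why: Dess–Martin oxidation of the C5 alcohol to the aldehyde without over-oxidation; no stereocentre is α to the new carbonyl.

Step 7
Reactants: 9 5-[(4S)-2,2-dimethyl-1,3-dioxolan-4-yl]-5-methylhexanal
Product: 10 (4S)-2,2-dimethyl-4-(2-methylhept-6-yn-2-yl)-1,3-dioxolane
Conditions: dimethyl (1-diazo-2-oxopropyl)phosphonate, K2CO3, MeOH, 0 °C → rt
Reagents that add atoms: dimethyl (1-diazo-2-oxopropyl)phosphonate, COP(=O)(OC)C(=[N+]=[N-])C(C)=O
Why: Ohira–Bestmann (Seyferth–Gilbert) homologation: methanolysis of the reagent gives the diazomethylphosphonate anion, which olefinates the aldehyde; loss of N2 and a 1,2-hydrogen shift give the terminal alkyne and add C6 under mild base.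

Step 8
Reactants: 10 (4S)-2,2-dimethyl-4-(2-methylhept-6-yn-2-yl)-1,3-dioxolane
Product: 11 (2S)-3,3-dimethyloct-7-yne-1,2-diol
Conditions: AcOH–H2O (4:1), 40 °C
Reagents that add atoms: none
Why: Acid hydrolysis of the isopropylidene ketal, needed because a ketal would be opened by AlMe3 in step 10; the alkyne is inert to aqueous acetic acid.

Step 9
Reactants: 11 (2S)-3,3-dimethyloct-7-yne-1,2-diol
Product: 12 (7S)-7,8-bis(TBSO)-6,6-dimethyloct-1-yne
Conditions: TBSOTf (2.5 equiv), 2,6-lutidine, CH2Cl2, −78 → 0 °C
Reagents that add atoms: tert-butyldimethylsilyl trifluoromethanesulfonate, CC(C)(C)[Si](C)(C)OS(=O)(=O)C(F)(F)F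
Why: Silylation with the silyl triflate, which is reactive enough for the hindered secondary hydroxyl beside the quaternary carbon; the alkyne C–H is not touched by 2,6-lutidine.

Step 10
Reactants: 12 (7S)-7,8-bis(TBSO)-6,6-dimethyloct-1-yne; 13 trimethylaluminium; 14 ethylene oxide
Product: 17 (3E,9S)-9,10-bis(TBSO)-4,8,8-trimethyldec-3-en-1-ol, via alkenyldimethylalane 15 (not isolated), via lithium alkenylalanate 16 (not isolated)
Conditions: 13 (2.5 equiv), Cp2ZrCl2 (0.25 equiv), CH2Cl2, 0 °C → rt; volatiles removed in vacuo; hexane, n-BuLi, 0 °C; then 14 (excess), THF, −30 °C → rt; aq. KNaC4H4O6 (potassium sodium tartrate) work-up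
Reagents that add atoms: none
Why: Cp2ZrCl2 and AlMe3 form a chloride-bridged Zr–Al methyl species that adds methyl and metal across the terminal alkyne through a four-centre syn transition state, methyl to the internal carbon C5 and metal to the terminus C6, and transmetalation leaves the (E)-alkenyldimethylalane 15. The closest known reaction type is the zirconium-catalysed (Negishi) methylalumination of terminal alkynes, followed by the known opening of epoxides by alkenylalanates. n-BuLi turns the weakly nucleophilic alane into the tetracoordinate alanate 16, from which the sp2 alkenyl group is transferred in preference to methyl or butyl in an SN2 opening of ethylene oxide with retention at C6, so that C5–CH3 and C6–C7 are formed in one flask and C4 and C7 end up trans. No ring is closed and no stereocentre is created; C11 is separated from the alkyne by the C1–C4 chain and is not touched. The step needs three selectivities, methyl delivery to C5, syn addition and alkenyl transfer; the first two are inherent in the four-centre addition to a terminal alkyl-substituted alkyne and the third in the higher migratory aptitude of the alkenyl group. The substrate secures them by having no propargylic or homopropargylic heteroatom that could redirect the metal and by carrying only silyl ethers, which neither bind nor react with AlMe3 as a free hydroxyl or a ketal would. Excess AlMe3 is removed before n-BuLi is added so that it neither consumes the base nor polymerises the epoxide.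

Step 11
Reactants: 17 (3E,9S)-9,10-bis(TBSO)-4,8,8-trimethyldec-3-en-1-ol
Product: 18 (3E,9S)-9,10-bis(TBSO)-1-iodo-4,8,8-trimethyldec-3-ene
Conditions: I2, PPh3, imidazole, CH2Cl2, 0 °C
Reagents that add atoms: iodine, II
Why: Appel-type iodination: iodide displaces the alkoxyphosphonium group at the primary carbon C8 by SN2; imidazole buffering keeps the silyl ethers and the alkene geometry.

Step 12
Reactants: 18 (3E,9S)-9,10-bis(TBSO)-1-iodo-4,8,8-trimethyldec-3-ene; 19 allyl (diethoxyphosphoryl)acetate
Product: 21 allyl (5E,11S)-11,12-bis(TBSO)-2-(diethoxyphosphoryl)-6,10,10-trimethyldodec-5-enoate, via sodium phosphonoacetate enolate 20 (not isolated)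
Conditions: 19 (2 equiv), NaH, THF, 0 °C → rt; then 18, DMF, 50 °C
Reagents that add atoms: none
Why: SN2 C-alkylation of the stabilised phosphonoacetate carbanion by the primary iodide forms C8–C9; an excess of 20 suppresses dialkylation, and the new C9 centre is formed without control, which is irrelevant because it becomes sp2 in step 15.

Step 13
Reactants: 21 allyl (5E,11S)-11,12-bis(TBSO)-2-(diethoxyphosphoryl)-6,10,10-trimethyldodec-5-enoate
Product: 22 allyl (5E,11S)-11-(TBSO)-2-(diethoxyphosphoryl)-12-hydroxy-6,10,10-trimethyldodec-5-enoate
Conditions: HF·pyridine, pyridine, THF, 0 °C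
Reagents that add atoms: none
Why: Fluoride-mediated desilylation under steric control: the primary silyl ether at C10 should be cleaved much faster than the secondary one at C11, which is shielded by the adjacent quaternary carbon; ester and phosphonate are inert.

Step 14
Reactants: 22 allyl (5E,11S)-11-(TBSO)-2-(diethoxyphosphoryl)-12-hydroxy-6,10,10-trimethyldodec-5-enoate
Product: 23 allyl (5E,11S)-11-(TBSO)-2-(diethoxyphosphoryl)-6,10,10-trimethyl-12-oxododec-5-enoate
Conditions: Dess–Martin periodinane, pyridine, CH2Cl2, 0 °C
Reagents that add atoms: none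
Why: Dess–Martin oxidation under buffered, non-basic conditions, chosen because the only α-hydrogen of the aldehyde is at the C11 stereocentre; 23 is used at once.

Step 15
Reactants: 23 allyl (5E,11S)-11-(TBSO)-2-(diethoxyphosphoryl)-6,10,10-trimethyl-12-oxododec-5-enoate
Product: 24 allyl (5E,9E,11R)-11-(TBSO)-1,1,5-trimethylcycloundeca-5,9-diene-9-carboxylate
Conditions: LiCl, DBU, MeCN, rt, high dilution (about 1 mM, slow addition of 23)
Reagents that add atoms: none
Why: Intramolecular Horner–Wadsworth–Emmons olefination under Masamune–Roush conditions: lithium chelation acidifies the phosphonate so that an amine base suffices, which protects C11 from epimerisation. The favoured E enoate has the ester trans to C11, that is C8 and C11 cis in the ring, which is also the less strained geometry of an eleven-membered ring; high dilution disfavours oligomers, and the gem-dimethyl group and the E alkene restrict the chain.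

Step 16
Reactants: 24 allyl (5E,9E,11R)-11-(TBSO)-1,1,5-trimethylcycloundeca-5,9-diene-9-carboxylate
Product: 25 allyl (5E,9E,11R)-11-hydroxy-1,1,5-trimethylcycloundeca-5,9-diene-9-carboxylate
Conditions: HF·pyridine (excess), THF, 0 °C → rt
Reagents that add atoms: none
Why: Desilylation of the hindered secondary ether with HF·pyridine in excess; hydroxyl and ester lie trans across C9=C10, so lactonisation is not possible.

Step 17
Reactants: 25 allyl (5E,9E,11R)-11-hydroxy-1,1,5-trimethylcycloundeca-5,9-diene-9-carboxylate
Product: 26 allyl (5E,9E,11R)-11-(benzoyloxy)-1,1,5-trimethylcycloundeca-5,9-diene-9-carboxylate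
Conditions: BzCl, pyridine, DMAP (cat.), CH2Cl2, 0 °C → rt
Reagents that add atoms: benzoyl chloride, O=C(Cl)c1ccccc1
Why: DMAP-catalysed O-acylation of the secondary allylic alcohol; the C11–O bond is not touched, so the configuration is retained.

Step 18
Reactants: 26 allyl (5E,9E,11R)-11-(benzoyloxy)-1,1,5-trimethylcycloundeca-5,9-diene-9-carboxylate
Product: 27 allyl (5R,6R,9E,11R)-11-(benzoyloxy)-5,6-epoxy-1,1,5-trimethylcycloundec-9-ene-9-carboxylate
Conditions: D-fructose-derived Shi ketone (1,2:4,5-di-O-isopropylidene-β-D-erythro-2,3-hexodiulo-2,6-pyranose, 0.3 equiv), KHSO5 (as 2KHSO5·KHSO4·K2SO4), K2CO3, Bu4NHSO4 (cat.), Na2B4O7 buffer, MeCN–CH2(OMe)2–H2O, 0 °C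
Reagents that add atoms: potassium peroxymonosulfate, [K+].[O-]S(=O)(=O)OO
Why: Shi asymmetric epoxidation: the chiral dioxirane formed from the ketone and KHSO5 transfers oxygen through a spiro transition state to the electron-rich trisubstituted C5=C6, while the conjugated C9=C10 and the monosubstituted allyl alkene should react far more slowly. The D-fructose-derived ketone attacks E olefins on the face that leads to (R,R) epoxides, which corresponds to 5R,6R here; concerted syn transfer keeps C4 and C7 trans.

Step 19
Reactants: 27 allyl (5R,6R,9E,11R)-11-(benzoyloxy)-5,6-epoxy-1,1,5-trimethylcycloundec-9-ene-9-carboxylate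
Product: 28 (5R,6R,9E,11R)-11-(benzoyloxy)-5,6-epoxy-1,1,5-trimethylcycloundec-9-ene-9-carboxylic acid
Conditions: Pd(PPh3)4 (5 mol %), morpholine, THF, 0 °C → rt; work-up at pH 4–5 (NaH2PO4 buffer)
Reagents that add atoms: none
Why: Tsuji–Trost deallylation: zerovalent palladium ionises the allyl ester to a π-allyl complex of divalent palladium and the carboxylate, and morpholine traps the allyl group. The medium is neutral, so epoxide and benzoate should survive; the C11 benzoate, secondary, neopentyl and on an electron-poor trisubstituted alkene, should ionise much more slowly than the unhindered allyl ester.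

## Compound list

1 | (S)-pantolactone, (3S)-3-hydroxy-4,4-dimethyloxolan-2-one | O=C1OCC(C)(C)[C@@H]1O | starting material
2 | (2S)-3,3-dimethylbutane-1,2,4-triol | OCC(C)(C)[C@H](O)CO | intermediate
3 | 2-[(4S)-2,2-dimethyl-1,3-dioxolan-4-yl]-2-methylpropan-1-ol | OCC(C)(C)[C@H]1COC(C)(C)O1 | intermediate
4 | 2-[(4S)-2,2-dimethyl-1,3-dioxolan-4-yl]-2-methylpropanal | O=CC(C)(C)[C@H]1COC(C)(C)O1 | intermediate
5 | (3-benzyloxypropyl)triphenylphosphonium bromide | c1ccccc1COCCC[P+](c1ccccc1)(c1ccccc1)c1ccccc1.[Br-] | starting material
6 | (3-benzyloxypropylidene)triphenylphosphorane | c1ccccc1COCCC=P(c1ccccc1)(c1ccccc1)c1ccccc1 | intermediate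
7 | (4S)-4-[(3Z)-6-(benzyloxy)-2-methylhex-3-en-2-yl]-2,2-dimethyl-1,3-dioxolane | c1ccccc1COCC/C=C\C(C)(C)[C@H]1COC(C)(C)O1 | intermediate
8 | 5-[(4S)-2,2-dimethyl-1,3-dioxolan-4-yl]-5-methylhexan-1-ol | OCCCCC(C)(C)[C@H]1COC(C)(C)O1 | intermediate
9 | 5-[(4S)-2,2-dimethyl-1,3-dioxolan-4-yl]-5-methylhexanal | O=CCCCC(C)(C)[C@H]1COC(C)(C)O1 | intermediate
10 | (4S)-2,2-dimethyl-4-(2-methylhept-6-yn-2-yl)-1,3-dioxolane | C#CCCCC(C)(C)[C@H]1COC(C)(C)O1 | intermediate
11 | (2S)-3,3-dimethyloct-7-yne-1,2-diol | C#CCCCC(C)(C)[C@H](O)CO | intermediate
12 | (7S)-7,8-bis[(tert-butyldimethylsilyl)oxy]-6,6-dimethyloct-1-yne | C#CCCCC(C)(C)[C@H](O[Si](C)(C)C(C)(C)C)CO[Si](C)(C)C(C)(C)C | intermediate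
13 | trimethylaluminium | C[Al](C)C | starting material
14 | ethylene oxide | C1CO1 | starting material
15 | [(1E,7S)-7,8-bis(TBSO)-2,6,6-trimethyloct-1-en-1-yl]dimethylalane | C[Al](C)/C=C(\C)CCCC(C)(C)[C@H](O[Si](C)(C)C(C)(C)C)CO[Si](C)(C)C(C)(C)C | intermediate
16 | lithium butyl[(1E,7S)-7,8-bis(TBSO)-2,6,6-trimethyloct-1-en-1-yl]dimethylalanate | [Li+].CCCC[Al-](C)(C)/C=C(\C)CCCC(C)(C)[C@H](O[Si](C)(C)C(C)(C)C)CO[Si](C)(C)C(C)(C)C | intermediate
17 | (3E,9S)-9,10-bis[(tert-butyldimethylsilyl)oxy]-4,8,8-trimethyldec-3-en-1-ol | OCC/C=C(\C)CCCC(C)(C)[C@H](O[Si](C)(C)C(C)(C)C)CO[Si](C)(C)C(C)(C)C | intermediate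
18 | (3E,9S)-9,10-bis[(tert-butyldimethylsilyl)oxy]-1-iodo-4,8,8-trimethyldec-3-ene | ICC/C=C(\C)CCCC(C)(C)[C@H](O[Si](C)(C)C(C)(C)C)CO[Si](C)(C)C(C)(C)C | intermediate
19 | allyl (diethoxyphosphoryl)acetate | C=CCOC(=O)CP(=O)(OCC)OCC | starting material
20 | sodium enolate of allyl (diethoxyphosphoryl)acetate | [Na+].C=CCOC([O-])=CP(=O)(OCC)OCC | intermediate
21 | allyl (5E,11S)-11,12-bis(TBSO)-2-(diethoxyphosphoryl)-6,10,10-trimethyldodec-5-enoate (C2 epimers) | C=CCOC(=O)C(CC/C=C(\C)CCCC(C)(C)[C@H](O[Si](C)(C)C(C)(C)C)CO[Si](C)(C)C(C)(C)C)P(=O)(OCC)OCC | intermediate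
22 | allyl (5E,11S)-11-(TBSO)-2-(diethoxyphosphoryl)-12-hydroxy-6,10,10-trimethyldodec-5-enoate (C2 epimers) | C=CCOC(=O)C(CC/C=C(\C)CCCC(C)(C)[C@H](O[Si](C)(C)C(C)(C)C)CO)P(=O)(OCC)OCC | intermediate
23 | allyl (5E,11S)-11-(TBSO)-2-(diethoxyphosphoryl)-6,10,10-trimethyl-12-oxododec-5-enoate (C2 epimers) | C=CCOC(=O)C(CC/C=C(\C)CCCC(C)(C)[C@H](O[Si](C)(C)C(C)(C)C)C=O)P(=O)(OCC)OCC | intermediate
24 | allyl (5E,9E,11R)-11-[(tert-butyldimethylsilyl)oxy]-1,1,5-trimethylcycloundeca-5,9-diene-9-carboxylate | CC1(C)CCC/C(C)=C/CC/C(C(=O)OCC=C)=C\[C@H]1O[Si](C)(C)C(C)(C)C | intermediate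
25 | allyl (5E,9E,11R)-11-hydroxy-1,1,5-trimethylcycloundeca-5,9-diene-9-carboxylate | CC1(C)CCC/C(C)=C/CC/C(C(=O)OCC=C)=C\[C@H]1O | intermediate
26 | allyl (5E,9E,11R)-11-(benzoyloxy)-1,1,5-trimethylcycloundeca-5,9-diene-9-carboxylate | CC1(C)CCC/C(C)=C/CC/C(C(=O)OCC=C)=C\[C@H]1OC(=O)c1ccccc1 | intermediate
27 | allyl (5R,6R,9E,11R)-11-(benzoyloxy)-5,6-epoxy-1,1,5-trimethylcycloundec-9-ene-9-carboxylate | CC1(C)CCC[C@@]2(C)O[C@@H]2CC/C(C(=O)OCC=C)=C\[C@H]1OC(=O)c1ccccc1 | intermediate
28 | (5R,6R,9E,11R)-11-(benzoyloxy)-5,6-epoxy-1,1,5-trimethylcycloundec-9-ene-9-carboxylic acid | CC1(C)CCC[C@@]2(C)O[C@@H]2CC/C(C(=O)O)=C\[C@H]1OC(=O)c1ccccc1 | target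

## Step count and least certain steps

Total: 19 steps. Longest linear sequence: 19 steps (1 → 28); 5, 13, 14 and 19 enter without sequences of their own.

Step 10 (key step).
- Most likely to fail: the group transfer from the alanate. A butyl or methyl group may be delivered in place of the alkenyl group, or the opening may be slow, so that the alkenyl metal is merely protonated on work-up. Residual AlMe3 may also polymerise the epoxide, and regiocontrol in the methylalumination may erode.
- Fallback: setting out from 12, the same methylalumination would be run and the alane 15 quenched with I2 to give (1E,7S)-7,8-bis(TBSO)-1-iodo-2,6,6-trimethyloct-1-ene F1. Iodine–lithium exchange (t-BuLi, Et2O, −78 °C) and opening of 14 by the alkenyllithium in the presence of BF3·OEt2 would return to the route at 17. The carbon–carbon bond to C7 then comes from a more nucleophilic organolithium.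

Step 15.
- Most likely to fail: intermolecular olefination (dimers and oligomers) may compete, because an eleven-membered ring is strained and entropically costly. Slow closure also lengthens the exposure of the aldehyde to base and invites epimerisation at C11.
- Fallback: a samarium-templated Reformatsky closure followed by dehydration.
  - Setting out from 18, alkylation of the lithium enolate of allyl acetate (LiN(i-Pr)2, THF–DMPU, −78 → −30 °C) would give allyl (5E,11S)-11,12-bis(TBSO)-6,10,10-trimethyldodec-5-enoate F2.
  - Enolisation and bromination (LiN(SiMe3)2, then N-bromosuccinimide, −78 °C) would give the α-bromo ester allyl (5E,11S)-2-bromo-11,12-bis(TBSO)-6,10,10-trimethyldodec-5-enoate F3.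
  - Selective removal of the primary silyl group as in step 13 would give the bromo alcohol allyl (5E,11S)-2-bromo-11-(TBSO)-12-hydroxy-6,10,10-trimethyldodec-5-enoate F4.
  - Dess–Martin oxidation would give the bromo aldehyde allyl (5E,11S)-2-bromo-11-(TBSO)-6,10,10-trimethyl-12-oxododec-5-enoate F5.
  - SmI2 in THF at high dilution would close the ring by intramolecular Reformatsky addition to the β-hydroxy ester allyl (5E,11S)-11-(TBSO)-10-hydroxy-1,1,5-trimethylcycloundec-5-ene-9-carboxylate F6.
  - Mesylation (MsCl, Et3N) and elimination with DBU would return to the route at 24.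

Step 18.
- Most likely to fail: facial selectivity. Only the outer face of the E alkene is accessible in each ring conformer, and if the conformer that exposes the required face is disfavoured, the ring's bias opposes the reagent and a mixture of epoxide diastereomers results.
- Fallback: the oxygen would be introduced on the open chain, where the reagent alone decides.
  - Setting out from 22, the same Shi epoxidation would give allyl (5R,6R,11S)-11-(TBSO)-2-(diethoxyphosphoryl)-5,6-epoxy-12-hydroxy-6,10,10-trimethyldodecanoate F7.
  - Dess–Martin oxidation would give the epoxy aldehyde allyl (5R,6R,11S)-11-(TBSO)-2-(diethoxyphosphoryl)-5,6-epoxy-6,10,10-trimethyl-12-oxododecanoate F8.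
  - The olefination of step 15 would give allyl (5R,6R,9E,11R)-11-(TBSO)-5,6-epoxy-1,1,5-trimethylcycloundec-9-ene-9-carboxylate F9.
  - Desilylation with Bu4NF buffered with AcOH (HF·pyridine would open the epoxide) would give allyl (5R,6R,9E,11R)-5,6-epoxy-11-hydroxy-1,1,5-trimethylcycloundec-9-ene-9-carboxylate F10.
  - Benzoylation as in step 17 would return to the route at 27.

Step 19.
- Most likely to fail: chemoselectivity. Zerovalent palladium may also ionise the allylic benzoate at C11, with loss or transposition of the benzoate, and the amine may open the epoxide if the reaction is prolonged.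
- Fallback: the palladium step would be run before the benzoate exists.
  - Setting out from 25, deallylation under the conditions of step 19 would give (5E,9E,11R)-11-hydroxy-1,1,5-trimethylcycloundeca-5,9-diene-9-carboxylic acid F11.
  - Benzoylation (BzCl, pyridine, DMAP; aqueous NaHCO3 to hydrolyse the mixed anhydride) would give (5E,9E,11R)-11-(benzoyloxy)-1,1,5-trimethylcycloundeca-5,9-diene-9-carboxylic acid F12.
  - Shi epoxidation of the carboxylate under the conditions of step 18 would return to the route at 28.

## Further compounds

F1 | step 10 | (1E,7S)-7,8-bis(TBSO)-1-iodo-2,6,6-trimethyloct-1-ene | I/C=C(\C)CCCC(C)(C)[C@H](O[Si](C)(C)C(C)(C)C)CO[Si](C)(C)C(C)(C)C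
F2 | step 15 | allyl (5E,11S)-11,12-bis(TBSO)-6,10,10-trimethyldodec-5-enoate | C=CCOC(=O)CCC/C=C(\C)CCCC(C)(C)[C@H](O[Si](C)(C)C(C)(C)C)CO[Si](C)(C)C(C)(C)C
F3 | step 15 | allyl (5E,11S)-2-bromo-11,12-bis(TBSO)-6,10,10-trimethyldodec-5-enoate (C2 epimers) | C=CCOC(=O)C(Br)CC/C=C(\C)CCCC(C)(C)[C@H](O[Si](C)(C)C(C)(C)C)CO[Si](C)(C)C(C)(C)C
F4 | step 15 | allyl (5E,11S)-2-bromo-11-(TBSO)-12-hydroxy-6,10,10-trimethyldodec-5-enoate (C2 epimers) | C=CCOC(=O)C(Br)CC/C=C(\C)CCCC(C)(C)[C@H](O[Si](C)(C)C(C)(C)C)CO
F5 | step 15 | allyl (5E,11S)-2-bromo-11-(TBSO)-6,10,10-trimethyl-12-oxododec-5-enoate (C2 epimers) | C=CCOC(=O)C(Br)CC/C=C(\C)CCCC(C)(C)[C@H](O[Si](C)(C)C(C)(C)C)C=O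
F6 | step 15 | allyl (5E,11S)-11-(TBSO)-10-hydroxy-1,1,5-trimethylcycloundec-5-ene-9-carboxylate (mixture at C9 and C10) | CC1(C)CCC/C(C)=C/CCC(C(=O)OCC=C)C(O)[C@H]1O[Si](C)(C)C(C)(C)C
F7 | step 18 | allyl (5R,6R,11S)-11-(TBSO)-2-(diethoxyphosphoryl)-5,6-epoxy-12-hydroxy-6,10,10-trimethyldodecanoate (C2 epimers) | C=CCOC(=O)C(CC[C@H]1O[C@]1(C)CCCC(C)(C)[C@H](O[Si](C)(C)C(C)(C)C)CO)P(=O)(OCC)OCC
F8 | step 18 | allyl (5R,6R,11S)-11-(TBSO)-2-(diethoxyphosphoryl)-5,6-epoxy-6,10,10-trimethyl-12-oxododecanoate (C2 epimers) | C=CCOC(=O)C(CC[C@H]1O[C@]1(C)CCCC(C)(C)[C@H](O[Si](C)(C)C(C)(C)C)C=O)P(=O)(OCC)OCC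
F9 | step 18 | allyl (5R,6R,9E,11R)-11-(TBSO)-5,6-epoxy-1,1,5-trimethylcycloundec-9-ene-9-carboxylate | CC1(C)CCC[C@@]2(C)O[C@@H]2CC/C(C(=O)OCC=C)=C\[C@H]1O[Si](C)(C)C(C)(C)C
F10 | step 18 | allyl (5R,6R,9E,11R)-5,6-epoxy-11-hydroxy-1,1,5-trimethylcycloundec-9-ene-9-carboxylate | CC1(C)CCC[C@@]2(C)O[C@@H]2CC/C(C(=O)OCC=C)=C\[C@H]1O
F11 | step 19 | (5E,9E,11R)-11-hydroxy-1,1,5-trimethylcycloundeca-5,9-diene-9-carboxylic acid | CC1(C)CCC/C(C)=C/CC/C(C(=O)O)=C\[C@H]1O
F12 | step 19 | (5E,9E,11R)-11-(benzoyloxy)-1,1,5-trimethylcycloundeca-5,9-diene-9-carboxylic acid | CC1(C)CCC/C(C)=C/CC/C(C(=O)O)=C\[C@H]1OC(=O)c1ccccc1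
A1 | alternative 1 | [(4E,6R)-6-(benzoyloxy)-7,7-dimethyl-11-oxo-4-(allyloxycarbonyl)dodec-4-en-1-yl]diphenylsulfonium trifluoromethanesulfonate | CC(=O)CCCC(C)(C)[C@H](OC(=O)c1ccccc1)/C=C(\CCC[S+](c1ccccc1)c1ccccc1)C(=O)OCC=C.[O-]S(=O)(=O)C(F)(F)F
A2 | alternative 1 | allyl (5R,6R,9E,11R)-11-(benzoyloxy)-5,6-epoxy-1,1,5-trimethylcycloundec-9-ene-9-carboxylate (identical with 27) | CC1(C)CCC[C@@]2(C)O[C@@H]2CC/C(C(=O)OCC=C)=C\[C@H]1OC(=O)c1ccccc1
A3 | alternative 2 | 2-(trimethylsilyl)ethyl ester of the trans-fused six–seven bicyclic hydroxy mesylate (target numbering: fusion bond C5–C11, angular OH on C11, angular CH3 on C5, mesylate on C6 cis to that methyl, C9=C10 enoate; one enantiomer shown) | CC1(C)CCC[C@]2(C)[C@@H](OS(C)(=O)=O)CCC(C(=O)OCC[Si](C)(C)C)=C[C@@]12O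
A4 | alternative 2 | 2-(trimethylsilyl)ethyl (5E,9E)-1,1,5-trimethyl-11-oxocycloundeca-5,9-diene-9-carboxylate | CC1(C)CCC/C(C)=C/CC/C(C(=O)OCC[Si](C)(C)C)=C\C1=O
A5 | alternative 3 | (3S)-5-[(tert-butyldimethylsilyl)oxy]-3-chloropentan-2-one | CC(=O)[C@@H](Cl)CCO[Si](C)(C)C(C)(C)C
A6 | alternative 3 | {(5S)-5-[(tert-butyldimethylsilyl)oxy]-6-[(4-methoxybenzyl)oxy]-4,4-dimethylhexyl}magnesium bromide | COc1ccc(COC[C@@H](O[Si](C)(C)C(C)(C)C)C(C)(C)CCC[Mg]Br)cc1
A7 | alternative 3 | tert-butyl{2-[(2R,3R)-3-{(5S)-5-[(tert-butyldimethylsilyl)oxy]-6-[(4-methoxybenzyl)oxy]-4,4-dimethylhexyl}-3-methyloxiran-2-yl]ethoxy}dimethylsilane | COc1ccc(COC[C@@H](O[Si](C)(C)C(C)(C)C)C(C)(C)CCC[C@@]2(C)O[C@@H]2CCO[Si](C)(C)C(C)(C)C)cc1
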